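(The numbers in the tables were computed with constants of no real substance; the scatter is artificial.)

We begin with the easy step: we watch what side product does once it has appeared.

| flask | substrate | reagent | temperature | remark | time |
|---|---|---|---|---|---|
| epsilon | 20 mM | 50 mM | 45 °C | run made earlier |  |
| gamma | 20 mM | 25 mM | 56 °C | run made earlier |  |
| alpha | 20 mM | 38 mM | 45 °C | run made earlier |  |
| south-west | 20 mM | 50.0 mM |  | everything together at the start at 20 °C, warmed to 50 °C at 12 h | 20 h |
| south-east | 20 mM (fed, over 12 h) | 50.0 mM | 50 °C | all else is in the flask from the start; the feed brings no volume worth counting | 20 h |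
| east | 20 mM | 50.0 mM | 50 °C | everything together at the start | 20 h |
| south | 20 mM (fed, over 12 h) | 50.0 mM |  | the addition at 20 °C, then warmed to 50 °C; the feed brings no volume worth counting | 20 h |

| run | time / h | side product / % | target / % |
|---|---|---|---|
| epsilon | 0.667 | 68.3 | 23.6 |
| epsilon | 2.00 | 69.2 | 23.7 |
| epsilon | 3.00 | 70.8 | 20.6 |
| epsilon | 5.00 | 68.9 | 16.7 |
| epsilon | 8.00 | 68.8 | 10.0 |
| epsilon | 10.0 | 68.2 | 8.7 |
| epsilon | 12.0 | 69.9 | 6.3 |
| gamma | 1.00 | 78.2 | 18.7 |
| gamma | 3.00 | 77.9 | 15.9 |
| gamma | 6.00 | 78.5 | 8.7 |
| gamma | 8.00 | 79.3 | 5.8 |
| gamma | 12.0 | 77.0 | 3.8 |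
| gamma | 15.0 | 80.2 | 1.2 |
| gamma | 20.0 | 76.9 | 1.3 |
| alpha | 3.00 | 72.8 | 19.1 |
| alpha | 6.00 | 74.6 | 12.8 |
| alpha | 8.00 | 73.0 | 11.5 |
| alpha | 12.0 | 74.5 | 7.1 |
| alpha | 15.0 | 73.7 | 7.3 |
| alpha | 20.0 | 73.2 | 3.5 |

(each reading ± 1 percentage point)

- which flask leads in amount of side product, in percent of the substrate charged ("all alike" within 1.5 percentage points) (south-west / south-east / east / south / all alike)
- how much side product is there at the end, in percent of the substrate charged: south-west
- how much side product is there at the end, in percent of the substrate charged: south-east
- how much side product is there at the end, in percent of the substrate charged: east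
- how much side product is there at the end, in percent of the substrate charged: south

- in percentages every species weighs as the substrate in it: one side product counts as two
- a reading or a percentage of target counts all its forms, free or not

1. Fade of target: in the epsilon run target falls from 23.7% at 2.00 h to 6.3% at 12.0 h, while side product stays between 68.2% and 70.8%. So the fade need not be known well for this question.

2. Our assumption: two substrate pair up to side product, while substrate and reagent give target. The share going to side product is then c(substrate)/(c(substrate) + c_bal), where c_bal is the balance concentration, the substrate level at which both routes run equally fast. This is a selectivity measure, and it must be known moderately well.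

3. Taking a batch as working at half its charge, the epsilon reading at 2.00 h gives c_bal = 4.45 mM.

4. Lifetime of substrate: the first epsilon reading of side product, 68.3% at 0.667 h, already lies among the later ones, so we take that time to span several lifetimes and use it as a ceiling on the lifetime.

5. South-east: the feed lasts 18.0 of these ceiling lifetimes, so we expect substrate to hold below about 1.11 mM, and our share to come to no more than about 20.0%. With half that lifetime our share is 11.1%, while the highest epsilon reading of side product, used for c_bal, gives 21.2%, so the lifetime is the number to know better.

The forecast names south-west as leader, with 78% there, 58% in south-east, 68% in east and 76% in south, holding that “feeding alone changes little”, and for south-east it differs from our lower figure.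

The flasks give 77.6% in south-west, 19.8% in south-east, 67.1% in east and 55.3% in south.

    substrate + reagent → target (k = 58.0 L mol⁻¹ h⁻¹, Ea = 65.0 kJ mol⁻¹)
    reagent + target → over-reaction product (k = 5.40 L mol⁻¹ h⁻¹, Ea = 75.0 kJ mol⁻¹)
    substrate + target ⇌ idle adduct, settled at all times (K = 69.0 L mol⁻¹, ΔH = −16.0 kJ mol⁻¹)
    2 substrate → side product (k = 450 L mol⁻¹ h⁻¹, Ea = 47.0 kJ mol⁻¹)
    (constants at 50 °C)

At the end of its feed, south-east held 0.741 mM of free substrate, less than c_bal. The neighbour of south-east charged with 30 mM of reagent tests the rule: scaling with reagent, c_bal becomes 2.67 mM and the ceiling on the level 1.85 mM, so our share comes to no more than about 40.9%, and that flask ends at 37.1%.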